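Ring C is disconnected at C3–C4. A rhodium-catalysed enantioselective intramolecular hydroacylation joins a formyl carbon (future C4) to the terminal CH2 (future C3) of an aryl 1-arylvinyl ether and delivers the formyl hydrogen to C2, so the pyranone ring and the only stereocentre arise in one isomerisation. The step exploits the C2(H)(aryl)–O1 unit β to the C4 ketone, and the latent symmetry of ring A about its C8a–C6 axis: the precursor is a symmetric 2-(1-arylvinyloxy)isophthalaldehyde made by ester methylenation and double ortho-formylation, either formyl group can become C4, and the spectator formyl at C8 is then converted into the 8-hydroxyl by Dakin oxidation.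

Key step: step 4

Assumption: the target is the (2S)-flavanone; the sense of induction of the rhodium catalyst on this new substrate cannot be predicted with certainty, so a test run settles the choice between the two commercial antipodes of DTBM-SEGPHOS.

Step 1
Reactants: 1 3,4,5-trimethoxyphenol; 2 3,4-dimethoxybenzoyl chloride
Product: 3 3,4,5-trimethoxyphenyl 3,4-dimethoxybenzoate
Conditions: Et3N, DMAP (cat.), CH2Cl2, 0 °C to rt
Reagents that add atoms: none
Why: DMAP-catalysed O-acylation (nucleophilic acyl substitution) of an unhindered, electron-rich phenol should proceed cleanly.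

Step 2
Reactants: 3 3,4,5-trimethoxyphenyl 3,4-dimethoxybenzoate
Product: 4 5-{[1-(3,4-dimethoxyphenyl)ethenyl]oxy}-1,2,3-trimethoxybenzene
Conditions: Cp2TiMe2 (2.5 equiv), toluene/THF, 70 °C, dark; filtration through basic Al2O3 (hexane/EtOAc, 1% Et3N)
Reagents that add atoms: dimethyltitanocene Cp2TiMe2, C[Ti](C)(C1C=CC=C1)C1C=CC=C1
Why: Petasis methylenation (titanium methylidene, oxatitanacyclobutane, cycloreversion) converts aryl benzoates into 1-aryloxy-1-arylethenes under non-acidic conditions that leave the methyl ethers and the acid-labile enol ether intact.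

Step 3
Reactants: 4 5-{[1-(3,4-dimethoxyphenyl)ethenyl]oxy}-1,2,3-trimethoxybenzene
Product: 9 2-{[1-(3,4-dimethoxyphenyl)ethenyl]oxy}-4,5,6-trimethoxybenzene-1,3-dicarbaldehyde, via aryllithium 5 (not isolated), via lithium aminoalkoxide 6 (not isolated), via lithiated aminoalkoxide 7 (not isolated), via dilithium bis(aminoalkoxide) 8 (not isolated)
Conditions: n-BuLi (1.1 equiv), TMEDA, THF, −20 °C; DMF (1.05 equiv), −78 °C; n-BuLi (1.3 equiv), −30 °C; DMF (3 equiv), −78 to 0 °C; pH 7 phosphate buffer
Reagents that add atoms: N,N-dimethylformamide, CN(C)C=O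
Why: Iterative directed ortho-metalation and formylation should work because each ring A C–H lies between the vinyloxy oxygen and a methoxy group, and the first DMF adduct, a lithium α-(dimethylamino)alkoxide, masks the first aldehyde (Comins-type in situ protection) while the second, symmetry-related C–H is lithiated and formylated in the same flask.

Step 4
Reactants: 9 2-{[1-(3,4-dimethoxyphenyl)ethenyl]oxy}-4,5,6-trimethoxybenzene-1,3-dicarbaldehyde
Product: 10 (2S)-2-(3,4-dimethoxyphenyl)-5,6,7-trimethoxy-4-oxo-3,4-dihydro-2H-chromene-8-carbaldehyde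
Conditions: [Rh(cod)Cl]2 (5 mol%), DTBM-SEGPHOS (10 mol%, the enantiomer that gives the (2S)-flavanone), NaB[3,5-(CF3)2C6H3]4 (10 mol%), 1,4-dioxane (0.05 M, degassed), 60 °C
Reagents that add atoms: none
Why: Proposed new method: the cationic monovalent rhodium bisphosphine complex should add oxidatively into a formyl C–H bond to give an acyl rhodium hydride (trivalent rhodium), the neighbouring enol ether alkene then inserts into Rh–H with the hydride going to the internal, aryl- and oxygen-bearing carbon (future C2), and C–C reductive elimination from the resulting seven-membered acyl(alkyl)rhodacycle forms C3–C4. The closest known reaction type is the rhodium/bisphosphine-catalysed enantioselective intramolecular hydroacylation of 1,1-disubstituted alkenes in ortho-allylbenzaldehydes and N-allylindole-2-carbaldehydes, which gives β-substituted six-membered benzo-fused ketones; here the benzylic CH2 (or N) of those substrates is replaced by the ether oxygen O1, so the alkene is an enol ether. Ring C is closed in the 6-endo-trig mode with respect to the alkene, both alkene carbons ending in the ring. The C2 stereocentre is created in the hydride-insertion step and is under catalyst control, the chiral bisphosphine selecting one enantiotopic face of the 1,1-disubstituted alkene of the achiral substrate. The step needs endo over exo regioselectivity (the exo mode would give a 2-methyl-2-arylbenzofuran-3-one), which the 1,1-disubstitution secures by disfavouring a tertiary α-oxy benzylic rhodium alkyl, helped by the bulky ligand; no selection between the two formyl groups is needed, since they are homotopic and give the same product. The spectator formyl group has no alkene within reach, and the moderate temperature should limit its decarbonylation.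

Step 5
Reactants: 10 (2S)-2-(3,4-dimethoxyphenyl)-5,6,7-trimethoxy-4-oxo-3,4-dihydro-2H-chromene-8-carbaldehyde
Product: 12 (2S)-2-(3,4-dimethoxyphenyl)-8-hydroxy-5,6,7-trimethoxy-2,3-dihydro-4H-chromen-4-one, via aryl formate 11 (not isolated)
Conditions: mCPBA (1.3 equiv), Na2HPO4, CH2Cl2, 0 °C to rt; then MeOH, Et3N (cat.), 0 °C
Reagents that add atoms: mCPBA (3-chloroperoxybenzoic acid), OOC(=O)c1cccc(Cl)c1
Why: In this Dakin-type Baeyer–Villiger oxidation the electron-rich ring A aryl group, oxygenated at both ortho positions and para to the formyl, should migrate in the Criegee intermediate far faster than the aryl ketone is oxidised, and the aryl formate is then cleaved by mild methanolysis that leaves C2 untouched.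

Compound list
1 | 3,4,5-trimethoxyphenol | COc1cc(O)cc(OC)c1OC | starting material
2 | 3,4-dimethoxybenzoyl chloride | COc1ccc(C(=O)Cl)cc1OC | starting material
3 | 3,4,5-trimethoxyphenyl 3,4-dimethoxybenzoate | COc1ccc(C(=O)Oc2cc(OC)c(OC)c(OC)c2)cc1OC | intermediate
4 | 5-{[1-(3,4-dimethoxyphenyl)ethenyl]oxy}-1,2,3-trimethoxybenzene | COc1ccc(C(=C)Oc2cc(OC)c(OC)c(OC)c2)cc1OC | intermediate
5 | (2-{[1-(3,4-dimethoxyphenyl)ethenyl]oxy}-4,5,6-trimethoxyphenyl)lithium | COc1ccc(C(=C)Oc2cc(OC)c(OC)c(OC)c2[Li])cc1OC | intermediate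
6 | lithium (dimethylamino)(2-{[1-(3,4-dimethoxyphenyl)ethenyl]oxy}-4,5,6-trimethoxyphenyl)methanolate | COc1ccc(C(=C)Oc2cc(OC)c(OC)c(OC)c2C([O-])N(C)C)cc1OC.[Li+] | intermediate
7 | 3-lithio derivative of 6 (lithium on the remaining ring A carbon, between the vinyloxy and methoxy carbons) | COc1ccc(C(=C)Oc2c([Li])c(OC)c(OC)c(OC)c2C([O-])N(C)C)cc1OC.[Li+] | intermediate
8 | dilithium (2-{[1-(3,4-dimethoxyphenyl)ethenyl]oxy}-4,5,6-trimethoxy-1,3-phenylene)bis[(dimethylamino)methanolate] | COc1ccc(C(=C)Oc2c(C([O-])N(C)C)c(OC)c(OC)c(OC)c2C([O-])N(C)C)cc1OC.[Li+].[Li+] | intermediate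
9 | 2-{[1-(3,4-dimethoxyphenyl)ethenyl]oxy}-4,5,6-trimethoxybenzene-1,3-dicarbaldehyde | COc1ccc(C(=C)Oc2c(C=O)c(OC)c(OC)c(OC)c2C=O)cc1OC | intermediate
10 | (2S)-2-(3,4-dimethoxyphenyl)-5,6,7-trimethoxy-4-oxo-3,4-dihydro-2H-chromene-8-carbaldehyde | COc1ccc([C@@H]2CC(=O)c3c(c(C=O)c(OC)c(OC)c3OC)O2)cc1OC | intermediate
11 | (2S)-2-(3,4-dimethoxyphenyl)-5,6,7-trimethoxy-4-oxo-3,4-dihydro-2H-chromen-8-yl formate | COc1ccc([C@@H]2CC(=O)c3c(c(OC=O)c(OC)c(OC)c3OC)O2)cc1OC | intermediate
12 | (2S)-2-(3,4-dimethoxyphenyl)-8-hydroxy-5,6,7-trimethoxy-2,3-dihydro-4H-chromen-4-one | COc1ccc([C@@H]2CC(=O)c3c(c(O)c(OC)c(OC)c3OC)O2)cc1OC | target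

Total step count: 5. Longest linear sequence: 5 steps (1 to 12).

Steps most likely to fail

Step 4 (proposed new method). The catalyst may be lost through decarbonylation of the acyl rhodium hydride, insertion may go the exo way, the enol ether may cyclise onto the aldehyde under Lewis-acid activation, or facial selectivity may be poor. Fallback with known chemistry, setting out from 9: thiol-catalysed radical-chain hydroacylation (tert-dodecanethiol, AIBN, chlorobenzene, 80 °C). The nucleophilic acyl radical should attack the terminal CH2 of the enol ether in the 6-endo mode, giving the stabilised α-oxy benzylic radical, which takes hydrogen from the thiol. This closes the same C3–C4 bond and should give racemic 2-(3,4-dimethoxyphenyl)-5,6,7-trimethoxy-4-oxo-3,4-dihydro-2H-chromene-8-carbaldehyde F1. Preparative HPLC on a cellulose tris(3,5-dimethylphenylcarbamate) phase then separates the enantiomers. The fallback comes back to the route at 10, and the (2R)-2-(3,4-dimethoxyphenyl)-5,6,7-trimethoxy-4-oxo-3,4-dihydro-2H-chromene-8-carbaldehyde F2 is set aside.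

Step 3. The second metalation may stay incomplete, or butyllithium may add to the enol ether or to the first DMF adduct, leaving mono-aldehyde and mixtures. Fallback setting out from 1, which fixes both positions by electrophilic bromination and replaces deprotonation by halogen–lithium exchange:
- NBS (2.1 equiv) in MeCN at 0 °C should give 2,6-dibromo-3,4,5-trimethoxyphenol F3.
- Acylation with 2 (Et3N, DMAP, CH2Cl2) gives 2,6-dibromo-3,4,5-trimethoxyphenyl 3,4-dimethoxybenzoate F4.
- Cp2TiMe2 in toluene at 70 °C gives 1,3-dibromo-2-{[1-(3,4-dimethoxyphenyl)ethenyl]oxy}-4,5,6-trimethoxybenzene F5.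
- Double bromine–lithium exchange with t-BuLi (4.2 equiv, THF, −78 °C) gives (2-{[1-(3,4-dimethoxyphenyl)ethenyl]oxy}-4,5,6-trimethoxy-1,3-phenylene)dilithium F6.
- DMF converts F6 into 8, and buffered work-up returns to the route at 9.

Step 5. The peracid may oxidise the ketone or the electron-rich rings in competition with formyl migration, or the pyranone may open and lose configuration at C2 while the formate is cleaved. Fallback setting out from 4, which carries the 8-oxygen as a tert-butyl ether from the metalation stage and needs no late oxidant: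
- Lithiation as in step 3 gives 5, and MgBr2·OEt2 converts it into (2-{[1-(3,4-dimethoxyphenyl)ethenyl]oxy}-4,5,6-trimethoxyphenyl)magnesium bromide F7.
- tert-Butyl perbenzoate (CC(C)(C)OOC(=O)c1ccccc1) oxygenates F7 to 2-tert-butoxy-1-{[1-(3,4-dimethoxyphenyl)ethenyl]oxy}-3,4,5-trimethoxybenzene F8.
- n-BuLi/TMEDA (THF, −20 °C) gives the aryllithium (3-tert-butoxy-2-{[1-(3,4-dimethoxyphenyl)ethenyl]oxy}-4,5,6-trimethoxyphenyl)lithium F9.
- DMF gives lithium (3-tert-butoxy-2-{[1-(3,4-dimethoxyphenyl)ethenyl]oxy}-4,5,6-trimethoxyphenyl)(dimethylamino)methanolate F10, and buffered work-up gives 3-tert-butoxy-2-{[1-(3,4-dimethoxyphenyl)ethenyl]oxy}-4,5,6-trimethoxybenzaldehyde F11.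
- Hydroacylation under the conditions of step 4 should give (2S)-8-tert-butoxy-2-(3,4-dimethoxyphenyl)-5,6,7-trimethoxy-2,3-dihydro-4H-chromen-4-one F12.
- TFA in CH2Cl2 at 0 °C cleaves the tert-butyl ether, and the fallback comes back to the route at 12.

Further compounds
F1 | step 4 | racemic 2-(3,4-dimethoxyphenyl)-5,6,7-trimethoxy-4-oxo-3,4-dihydro-2H-chromene-8-carbaldehyde | COc1ccc(C2CC(=O)c3c(c(C=O)c(OC)c(OC)c3OC)O2)cc1OC
F2 | step 4 | (2R)-2-(3,4-dimethoxyphenyl)-5,6,7-trimethoxy-4-oxo-3,4-dihydro-2H-chromene-8-carbaldehyde | COc1ccc([C@H]2CC(=O)c3c(c(C=O)c(OC)c(OC)c3OC)O2)cc1OC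
F3 | step 3 | 2,6-dibromo-3,4,5-trimethoxyphenol | Oc1c(Br)c(OC)c(OC)c(OC)c1Br
F4 | step 3 | 2,6-dibromo-3,4,5-trimethoxyphenyl 3,4-dimethoxybenzoate | COc1ccc(C(=O)Oc2c(Br)c(OC)c(OC)c(OC)c2Br)cc1OC
F5 | step 3 | 1,3-dibromo-2-{[1-(3,4-dimethoxyphenyl)ethenyl]oxy}-4,5,6-trimethoxybenzene | COc1ccc(C(=C)Oc2c(Br)c(OC)c(OC)c(OC)c2Br)cc1OC
F6 | step 3 | (2-{[1-(3,4-dimethoxyphenyl)ethenyl]oxy}-4,5,6-trimethoxy-1,3-phenylene)dilithium | COc1ccc(C(=C)Oc2c([Li])c(OC)c(OC)c(OC)c2[Li])cc1OC
F7 | step 5 | (2-{[1-(3,4-dimethoxyphenyl)ethenyl]oxy}-4,5,6-trimethoxyphenyl)magnesium bromide | COc1ccc(C(=C)Oc2cc(OC)c(OC)c(OC)c2[Mg]Br)cc1OC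
F8 | step 5 | 2-tert-butoxy-1-{[1-(3,4-dimethoxyphenyl)ethenyl]oxy}-3,4,5-trimethoxybenzene | COc1ccc(C(=C)Oc2cc(OC)c(OC)c(OC)c2OC(C)(C)C)cc1OC
F9 | step 5 | (3-tert-butoxy-2-{[1-(3,4-dimethoxyphenyl)ethenyl]oxy}-4,5,6-trimethoxyphenyl)lithium | COc1ccc(C(=C)Oc2c([Li])c(OC)c(OC)c(OC)c2OC(C)(C)C)cc1OC
F10 | step 5 | lithium (3-tert-butoxy-2-{[1-(3,4-dimethoxyphenyl)ethenyl]oxy}-4,5,6-trimethoxyphenyl)(dimethylamino)methanolate | COc1ccc(C(=C)Oc2c(C([O-])N(C)C)c(OC)c(OC)c(OC)c2OC(C)(C)C)cc1OC.[Li+]
F11 | step 5 | 3-tert-butoxy-2-{[1-(3,4-dimethoxyphenyl)ethenyl]oxy}-4,5,6-trimethoxybenzaldehyde | COc1ccc(C(=C)Oc2c(C=O)c(OC)c(OC)c(OC)c2OC(C)(C)C)cc1OC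
F12 | step 5 | (2S)-8-tert-butoxy-2-(3,4-dimethoxyphenyl)-5,6,7-trimethoxy-2,3-dihydro-4H-chromen-4-one | COc1ccc([C@@H]2CC(=O)c3c(c(OC(C)(C)C)c(OC)c(OC)c3OC)O2)cc1OC
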